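**Retrosynthetic overview**
1. Target 26 ⇐ O‑debenzylation of keto lactone 25. C4 is α to the aryl ketone and is set by equilibration; only the quaternary carbinol C3 needs absolute control.
2. 25 ⇐ nitro lactone 22 by a Nef reaction. The γ‑lactone (the only ring of the target, formed last) is closed by translactonisation of a temporary Seebach dioxolanone ring (formed first), which also frees the tertiary OH.
3. Key late coupling: Michael addition of the enolate of dioxolanone 17 (one aryl‑C3 half) to nitroalkene 12 (the other aryl‑C3 half; nitro = masked ketone), forming C3–C4.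
4. 17 ⇐ (R)‑aryllactic acid ⇐ ArMgBr + methyl (R)‑glycidate; 12 ⇐ ArCH2NO2 + TBSOCH2CHO (Henry, dehydration).
5. Both aryl halves ⇐ aryl bromide 4 ⇐ catechol (O‑methylation, para‑bromination, O‑benzylation).

Assumption: methyl (R)‑glycidate is bought as the single enantiomer; MeI, BnBr, TBSCl and pivalaldehyde are treated as reagents (methyl ether, protecting groups, auxiliary).

**Route**

Step 1
Reactants: 1 catechol
Product: 2 guaiacol (2‑methoxyphenol)
Conditions: MeI (1.0 equiv), K2CO3, acetone, reflux; distil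
Reagents that add atoms: iodomethane, CI
Why: Williamson mono‑O‑methylation with one equivalent of MeI; veratrole and unreacted catechol are removed by base extraction and distillation.

Step 2
Reactants: 2 guaiacol
Product: 3 4‑bromo‑2‑methoxyphenol
Conditions: NBS, MeCN, 0 °C
Reagents that add atoms: N‑bromosuccinimide, O=C1CCC(=O)N1Br
Why: Electrophilic aromatic bromination goes para to the free OH, the stronger director, giving the 4‑hydroxy‑3‑methoxy pattern.

Step 3
Reactants: 3 4‑bromo‑2‑methoxyphenol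
Product: 4 1‑(benzyloxy)‑4‑bromo‑2‑methoxybenzene
Conditions: BnBr, K2CO3, DMF, 60 °C
Reagents that add atoms: benzyl bromide, BrCc1ccccc1
Why: Williamson etherification protects the phenol for the organometallic and enolate steps.

Step 4
Reactants: 4 1‑(benzyloxy)‑4‑bromo‑2‑methoxybenzene; 5 nitromethane
Product: 6 1‑(benzyloxy)‑2‑methoxy‑4‑(nitromethyl)benzene
Conditions: Pd2(dba)3 (2.5 mol %), XPhos (6 mol %), Cs2CO3, 5 (10 equiv), 1,4‑dioxane, 4 Å MS, 50 °C
Reagents that add atoms: none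
Why: Pd‑catalysed cross‑coupling (α‑arylation) of nitromethane; the acidic product sits as its nitronate, which blocks a second arylation.

Step 5
Reactants: 7 ethylene glycol
Product: 8 2‑[(tert‑butyldimethylsilyl)oxy]ethan‑1‑ol
Conditions: TBSCl (1 equiv), imidazole, 7 (5 equiv), THF, 0 °C → rt
Reagents that add atoms: tert‑butyldimethylsilyl chloride, CC(C)(C)[Si](C)(C)Cl
Why: Statistical mono‑silylation with excess diol; the excess is washed out with water.

Step 6
Reactants: 8 2‑[(tert‑butyldimethylsilyl)oxy]ethan‑1‑ol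
Product: 9 [(tert‑butyldimethylsilyl)oxy]acetaldehyde
Conditions: Dess–Martin periodinane, CH2Cl2, rt
Reagents that add atoms: none
Why: Dess–Martin oxidation of the primary alcohol stops at the aldehyde and leaves the silyl ether alone.

Step 7
Reactants: 6 1‑(benzyloxy)‑2‑methoxy‑4‑(nitromethyl)benzene; 9 [(tert‑butyldimethylsilyl)oxy]acetaldehyde
Product: 10 1‑[4‑(benzyloxy)‑3‑methoxyphenyl]‑3‑[(tert‑butyldimethylsilyl)oxy]‑1‑nitropropan‑2‑ol (diastereomer mixture)
Conditions: DBU (5 mol %), THF, 0 °C → rt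
Reagents that add atoms: none
Why: Base‑catalysed Henry (nitroaldol) addition to an unhindered α‑silyloxy aldehyde; both new centres are removed in step 8.

Step 8
Reactants: 10 nitro alcohol
Product: 12 (E)‑{[3‑(4‑(benzyloxy)‑3‑methoxyphenyl)‑3‑nitroprop‑2‑en‑1‑yl]oxy}(tert‑butyl)dimethylsilane, via nitro mesylate 11 (not isolated)
Conditions: MsCl, Et3N, CH2Cl2, −20 → 0 °C
Reagents that add atoms: none
Why: O‑mesylation then E1cB elimination (nitroaldol dehydration) gives the conjugated α‑aryl nitroalkene; its geometry (E expected) does not matter because both alkene carbons are reworked later.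

Step 9
Reactants: 4 1‑(benzyloxy)‑4‑bromo‑2‑methoxybenzene; 13 methyl (R)‑glycidate
Product: 15 methyl (2R)‑3‑[4‑(benzyloxy)‑3‑methoxyphenyl]‑2‑hydroxypropanoate, via aryl Grignard reagent 14 (not isolated)
Conditions: Mg, THF, 40 °C; CuI (10 mol %), 13, −40 → −20 °C; 1 M HCl
Reagents that add atoms: none
Why: Copper‑catalysed SN2 opening of the epoxide at the unsubstituted C3 outpaces ester attack at low temperature and leaves C2 untouched, so the (R) centre comes from the glycidate.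

Step 10
Reactants: 15 methyl (2R)‑aryllactate
Product: 16 (2R)‑3‑[4‑(benzyloxy)‑3‑methoxyphenyl]‑2‑hydroxypropanoic acid
Conditions: LiOH, THF–H2O, 0 °C → rt; 1 M HCl
Reagents that add atoms: lithium hydroxide, [Li+].[OH-]
Why: Mild saponification of an α‑hydroxy ester, which does not racemise under these conditions.

Step 11
Reactants: 16 (2R)‑aryllactic acid
Product: 17 (2R,5R)‑5‑[4‑(benzyloxy)‑3‑methoxybenzyl]‑2‑tert‑butyl‑1,3‑dioxolan‑4‑one (cis)
Conditions: t‑BuCHO, TsOH·H2O (cat.), H2SO4 (cat.), CH2Cl2–pentane, reflux (Dean–Stark); recrystallise to pure cis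
Reagents that add atoms: pivalaldehyde, CC(C)(C)C=O
Why: Seebach acetalisation gives mainly the cis acetal, which stores the C5 configuration in the new acetal centre (self‑regeneration of stereocentres); the minor trans isomer must be removed because it would give the enantiomeric enolate.

Step 12
Reactants: 17 cis‑dioxolanone; 12 nitroalkene
Product: 20 (2R,5S)‑5‑[4‑(benzyloxy)‑3‑methoxybenzyl]‑5‑{1‑[4‑(benzyloxy)‑3‑methoxyphenyl]‑3‑[(tert‑butyldimethylsilyl)oxy]‑1‑nitropropan‑2‑yl}‑2‑tert‑butyl‑1,3‑dioxolan‑4‑one (mixture of side‑chain epimers), via lithium enolate 18 (not isolated), via lithium nitronate 19 (not isolated)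
Conditions: LDA, THF, −78 °C; 12, −78 °C; AcOH, −78 °C
Reagents that add atoms: none
Why: Michael addition of the Seebach dioxolanone enolate to the nitroalkene occurs trans to the tert‑butyl group, so the new C–C bond replaces the original α‑H with retention and fixes the quaternary carbinol centre (C3 S of the target); the two side‑chain centres form as mixtures and are erased or equilibrated later.

Step 13
Reactants: 20 Michael adduct
Product: 22 (3S)‑3‑[4‑(benzyloxy)‑3‑methoxybenzyl]‑4‑{[4‑(benzyloxy)‑3‑methoxyphenyl](nitro)methyl}‑3‑hydroxyoxolan‑2‑one (mixture of epimers at C4 and the nitro carbon), via free primary alcohol 21 (not isolated)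
Conditions: 2 M aq. HCl–THF, rt → 40 °C
Reagents that add atoms: none
Why: Acidic cleavage of the primary TBS ether, then acid‑catalysed translactonisation of the freed alcohol onto the dioxolanone carbonyl, closes the γ‑lactone, expels pivalaldehyde and unveils the tertiary OH without touching C3.

Step 14
Reactants: 22 nitro lactone
Product: 25 (3S,4S)‑4‑[4‑(benzyloxy)‑3‑methoxybenzoyl]‑3‑[4‑(benzyloxy)‑3‑methoxybenzyl]‑3‑hydroxyoxolan‑2‑one, via potassium nitronate 23 (not isolated), via C4‑epimeric keto lactone 24 (not isolated)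
Conditions: t‑BuOK (1.0 equiv), THF, −78 → 0 °C; DMDO (acetone), 0 °C; then Et3N (cat.), CH2Cl2, rt
Reagents that add atoms: dimethyldioxirane, CC1(C)OO1
Why: Oxidative Nef reaction of the benzylic nitronate gives the aryl ketone, and amine‑catalysed enolisation then equilibrates C4 to what should be the more stable epimer (4S), with the aroyl group trans to the larger benzyl group and cis to the OH it can hydrogen‑bond to.

Step 15
Reactants: 25 dibenzyl keto lactone
Product: 26 (3S,4S)‑3‑hydroxy‑4‑(4‑hydroxy‑3‑methoxybenzoyl)‑3‑(4‑hydroxy‑3‑methoxybenzyl)oxolan‑2‑one (target)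
Conditions: H2 (1 atm), 10 % Pd/C, EtOAc, rt
Reagents that add atoms: none
Why: Neutral catalytic hydrogenolysis removes both aryl benzyl ethers and should leave the electron‑rich aryl ketone, the lactone and both stereocentres intact.

**Compound list**
1 | catechol | Oc1ccccc1O | starting material
2 | guaiacol | COc1ccccc1O | intermediate
3 | 4‑bromo‑2‑methoxyphenol | COc1cc(Br)ccc1O | intermediate
4 | 1‑(benzyloxy)‑4‑bromo‑2‑methoxybenzene | COc1cc(Br)ccc1OCc1ccccc1 | intermediate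
5 | nitromethane | C[N+](=O)[O-] | starting material
6 | 1‑(benzyloxy)‑2‑methoxy‑4‑(nitromethyl)benzene | COc1cc(C[N+](=O)[O-])ccc1OCc1ccccc1 | intermediate
7 | ethylene glycol | OCCO | starting material
8 | 2‑[(tert‑butyldimethylsilyl)oxy]ethan‑1‑ol | CC(C)(C)[Si](C)(C)OCCO | intermediate
9 | [(tert‑butyldimethylsilyl)oxy]acetaldehyde | CC(C)(C)[Si](C)(C)OCC=O | intermediate
10 | 1‑[4‑(benzyloxy)‑3‑methoxyphenyl]‑3‑[(tert‑butyldimethylsilyl)oxy]‑1‑nitropropan‑2‑ol (diastereomer mixture) | COc1cc(C(C(O)CO[Si](C)(C)C(C)(C)C)[N+](=O)[O-])ccc1OCc1ccccc1 | intermediate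
11 | methanesulfonate of 10 (not isolated) | COc1cc(C(C(OS(C)(=O)=O)CO[Si](C)(C)C(C)(C)C)[N+](=O)[O-])ccc1OCc1ccccc1 | intermediate
12 | (E)‑{[3‑(4‑(benzyloxy)‑3‑methoxyphenyl)‑3‑nitroprop‑2‑en‑1‑yl]oxy}(tert‑butyl)dimethylsilane | [O-][N+](=O)/C(=C/CO[Si](C)(C)C(C)(C)C)c1ccc(OCc2ccccc2)c(OC)c1 | intermediate
13 | methyl (R)‑glycidate (methyl (2R)‑oxirane‑2‑carboxylate) | COC(=O)[C@H]1CO1 | starting material
14 | [4‑(benzyloxy)‑3‑methoxyphenyl]magnesium bromide (not isolated) | COc1cc([Mg]Br)ccc1OCc1ccccc1 | intermediate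
15 | methyl (2R)‑3‑[4‑(benzyloxy)‑3‑methoxyphenyl]‑2‑hydroxypropanoate | COC(=O)[C@H](O)Cc1ccc(OCc2ccccc2)c(OC)c1 | intermediate
16 | (2R)‑3‑[4‑(benzyloxy)‑3‑methoxyphenyl]‑2‑hydroxypropanoic acid | OC(=O)[C@H](O)Cc1ccc(OCc2ccccc2)c(OC)c1 | intermediate
17 | (2R,5R)‑5‑[4‑(benzyloxy)‑3‑methoxybenzyl]‑2‑tert‑butyl‑1,3‑dioxolan‑4‑one | CC(C)(C)[C@H]1OC(=O)[C@@H](Cc2ccc(OCc3ccccc3)c(OC)c2)O1 | intermediate
18 | lithium enolate of 17 (not isolated) | CC(C)(C)[C@H]1OC(O[Li])=C(Cc2ccc(OCc3ccccc3)c(OC)c2)O1 | intermediate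
19 | lithium nitronate of 20 (not isolated) | CC(C)(C)[C@H]1OC(=O)[C@](Cc2ccc(OCc3ccccc3)c(OC)c2)(C(CO[Si](C)(C)C(C)(C)C)C(c2ccc(OCc3ccccc3)c(OC)c2)=[N+]([O-])[O-])O1.[Li+] | intermediate
20 | (2R,5S)‑5‑[4‑(benzyloxy)‑3‑methoxybenzyl]‑5‑{1‑[4‑(benzyloxy)‑3‑methoxyphenyl]‑3‑[(tert‑butyldimethylsilyl)oxy]‑1‑nitropropan‑2‑yl}‑2‑tert‑butyl‑1,3‑dioxolan‑4‑one (side‑chain epimers) | CC(C)(C)[C@H]1OC(=O)[C@](Cc2ccc(OCc3ccccc3)c(OC)c2)(C(CO[Si](C)(C)C(C)(C)C)C(c2ccc(OCc3ccccc3)c(OC)c2)[N+](=O)[O-])O1 | intermediate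
21 | desilylated primary alcohol of 20 (not isolated) | CC(C)(C)[C@H]1OC(=O)[C@](Cc2ccc(OCc3ccccc3)c(OC)c2)(C(CO)C(c2ccc(OCc3ccccc3)c(OC)c2)[N+](=O)[O-])O1 | intermediate
22 | (3S)‑3‑[4‑(benzyloxy)‑3‑methoxybenzyl]‑4‑{[4‑(benzyloxy)‑3‑methoxyphenyl](nitro)methyl}‑3‑hydroxyoxolan‑2‑one (epimers at C4 and the nitro carbon) | COc1cc(C[C@@]2(O)C(=O)OCC2C(c2ccc(OCc3ccccc3)c(OC)c2)[N+](=O)[O-])ccc1OCc1ccccc1 | intermediate
23 | potassium nitronate of 22 (not isolated) | COc1cc(C[C@@]2(O)C(=O)OCC2C(c2ccc(OCc3ccccc3)c(OC)c2)=[N+]([O-])[O-])ccc1OCc1ccccc1.[K+] | intermediate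
24 | (3S,4R)‑4‑[4‑(benzyloxy)‑3‑methoxybenzoyl]‑3‑[4‑(benzyloxy)‑3‑methoxybenzyl]‑3‑hydroxyoxolan‑2‑one (C4 epimer, not isolated) | COc1cc(C[C@@]2(O)C(=O)OC[C@H]2C(=O)c2ccc(OCc3ccccc3)c(OC)c2)ccc1OCc1ccccc1 | intermediate
25 | (3S,4S)‑4‑[4‑(benzyloxy)‑3‑methoxybenzoyl]‑3‑[4‑(benzyloxy)‑3‑methoxybenzyl]‑3‑hydroxyoxolan‑2‑one | COc1cc(C[C@@]2(O)C(=O)OC[C@@H]2C(=O)c2ccc(OCc3ccccc3)c(OC)c2)ccc1OCc1ccccc1 | intermediate
26 | (3S,4S)‑3‑hydroxy‑4‑(4‑hydroxy‑3‑methoxybenzoyl)‑3‑(4‑hydroxy‑3‑methoxybenzyl)oxolan‑2‑one | COc1cc(C[C@@]2(O)C(=O)OC[C@@H]2C(=O)c2ccc(O)c(OC)c2)ccc1O | target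

**Step count**
Total steps: 15.
Longest linear sequence: 10 (steps 1, 2, 3, 4, 7, 8, 12, 13, 14, 15; the branch through steps 9–11 is equally long).

**Steps most likely to fail, with fallbacks**

Step 12 is the main risk: a hindered, fully substituted enolate must add to a trisubstituted nitroalkene, and the basic enolate may instead remove a γ‑proton of 12. The fallback drops the basic enolate for a Mukaiyama–Michael addition. Setting out from 17, enolate 18 is silylated (LDA, TMSCl, THF, −78 °C) to the silyl ketene acetal {[(2R)‑5‑[4‑(benzyloxy)‑3‑methoxybenzyl]‑2‑tert‑butyl‑1,3‑dioxol‑4‑yl]oxy}trimethylsilane F1. This neutral nucleophile is added to 12 under Lewis‑acid activation (TiCl2(Oi‑Pr)2, CH2Cl2, −78 °C), again trans to the tert‑butyl group. The resulting trimethylsilyl nitronate of 20 F2 is not isolated; aqueous AcOH work‑up hydrolyses it and the route is rejoined at 20.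

Step 14 is the second risk: the Nef reaction may over‑oxidise the electron‑rich arenes, or the brief basic phase may trigger retro‑aldol or β‑elimination of the product. The fallback unmasks the ketone reductively. Setting out from 22, the nitro group is reduced to the oxime (3S)‑3‑[4‑(benzyloxy)‑3‑methoxybenzyl]‑4‑{[4‑(benzyloxy)‑3‑methoxyphenyl](hydroxyimino)methyl}‑3‑hydroxyoxolan‑2‑one F3 (SnCl2, PhSH, Et3N, MeCN, rt). The oxime is cleaved with buffered aqueous TiCl3 (NH4OAc, THF–H2O, rt) to the 24/25 mixture, which catalytic Et3N in CH2Cl2 funnels to 25, where the route is rejoined.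

Step 8 is the third risk: retro‑Henry cleavage under MsCl/Et3N, or polymerisation of the isolated α‑aryl nitroalkene 12. The fallback never isolates 12. Setting out from 10, acid‑catalysed acetylation (Ac2O, Sc(OTf)3 cat., MeCN, 0 °C) gives the stable nitro acetate 1‑[4‑(benzyloxy)‑3‑methoxyphenyl]‑3‑[(tert‑butyldimethylsilyl)oxy]‑1‑nitropropan‑2‑yl acetate F4. F4 is added at −78 °C to two equivalents of enolate 18: the first equivalent eliminates acetate (E1cB) to release 12 in the flask and returns one equivalent of 17, the second adds to give 19. The AcOH quench rejoins the route at 20.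

Further compounds
F1 | step 12 | {[(2R)‑5‑[4‑(benzyloxy)‑3‑methoxybenzyl]‑2‑tert‑butyl‑1,3‑dioxol‑4‑yl]oxy}trimethylsilane | CC(C)(C)[C@H]1OC(O[Si](C)(C)C)=C(Cc2ccc(OCc3ccccc3)c(OC)c2)O1
F2 | step 12 | trimethylsilyl nitronate of 20 (not isolated) | CC(C)(C)[C@H]1OC(=O)[C@](Cc2ccc(OCc3ccccc3)c(OC)c2)(C(CO[Si](C)(C)C(C)(C)C)C(c2ccc(OCc3ccccc3)c(OC)c2)=[N+]([O-])O[Si](C)(C)C)O1
F3 | step 14 | (3S)‑3‑[4‑(benzyloxy)‑3‑methoxybenzyl]‑4‑{[4‑(benzyloxy)‑3‑methoxyphenyl](hydroxyimino)methyl}‑3‑hydroxyoxolan‑2‑one | COc1cc(C[C@@]2(O)C(=O)OCC2C(=NO)c2ccc(OCc3ccccc3)c(OC)c2)ccc1OCc1ccccc1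
F4 | step 8 | 1‑[4‑(benzyloxy)‑3‑methoxyphenyl]‑3‑[(tert‑butyldimethylsilyl)oxy]‑1‑nitropropan‑2‑yl acetate | COc1cc(C(C(OC(C)=O)CO[Si](C)(C)C(C)(C)C)[N+](=O)[O-])ccc1OCc1ccccc1
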